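The seven-membered ring is closed last, between the gem-dimethyl carbon C6 and the cyclobutane methine C5 (longipinane numbering). C5 is the carbonyl carbon of the cyclobutanone that an intramolecular vinylketene–alkene [2+2] cycloaddition delivers with the bicyclo[3.1.1]heptane core, and C6 flanks the C7 carbinol. An iron-hydride hydrogen-atom transfer therefore turns a C6 isopropenyl group into a tertiary radical that adds 7-exo to the C5 tosylhydrazone; loss of sulfinate and N2 leaves C5–H. One operation makes the ring, the quaternary C6 and the C5 stereocentre. The precursor is a bergamotane-type bicyclic enone hydrazone bearing the tartrate-derived C7–C9 chain on C10; one catalytically set carbinol (C1) relays the core chirality.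

Key step: step 16

Remark: atom numbers are those of the longipinane skeleton (C1 ketone, C2=C3 with methyl on C3, C4 and C11 bridgeheads, C5 cyclobutane CH, C6 CMe2, C7 OH, C8 angelate, C9 2-methylbutanoate, C10 quaternary methyl-bearing carbon) and are used for the open-chain precursors as well.
Remark: (R)-2-methylbutanoic acid, angelic acid and the chiral bisphosphoramide of step 4 are taken as purchasable.

Step 1
Reactants: 1 but-2-yn-1-ol
Product: 2 (E)-3-iodobut-2-en-1-ol
Conditions: Cp2ZrCl2, i-Bu2AlH, THF, 0 °C; then I2, −78 °C → rt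
Reagents that add atoms: iodine, II
Why: Hydrozirconation–iodination, in which Cp2Zr(H)Cl formed in the flask adds syn across the alkyne with zirconium on the methyl-bearing carbon and iodinolysis goes with retention, should fix the E geometry later needed for C10=C11.

Step 2
Reactants: 2 (E)-3-iodobut-2-en-1-ol
Product: 3 (E)-3-iodobut-2-enal
Conditions: MnO2, CH2Cl2, rt
Reagents that add atoms: none
Why: Chemoselective MnO2 oxidation of the allylic alcohol should leave the vinyl iodide and its geometry untouched.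

Step 3
Reactants: 4 methyl 3-methylbut-2-enoate
Product: 5 tert-butyl[(1-methoxy-3-methylbuta-1,3-dien-1-yl)oxy]dimethylsilane
Conditions: LiN(i-Pr)2, THF/DMPU, −78 °C; then TBSCl
Reagents that add atoms: tert-butyldimethylsilyl chloride, CC(C)(C)[Si](C)(C)Cl
Why: Kinetic γ-deprotonation of the senecioate and O-silylation of the extended enolate should give the silyl dienol ether (silyl ketene acetal formation).

Step 4
Reactants: 3 (E)-3-iodobut-2-enal; 5 silyl dienol ether
Product: 6 methyl (2E,5S,6E)-5-hydroxy-7-iodo-3-methylocta-2,6-dienoate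
Conditions: SiCl4, (S,S)-N,N'-bis(3,5-dimethyl-4-oxido-4,5-dihydro-3H-dinaphtho[2,1-d:1',2'-f][1,3,2]diazaphosphepin-4-yl)-N,N'-dimethylpentane-1,5-diamine (5 mol %), i-Pr2NEt, CH2Cl2, −78 °C; aq NaHCO3
Reagents that add atoms: none
Why: Enantioselective vinylogous Mukaiyama aldol reaction under Lewis-base activation of SiCl4, in which the dienolate attacks only through its γ-carbon and the chiral phosphoramide–silicon cation selects the aldehyde face, should set the 5S carbinol (future C1), the one stereocentre set by catalysis; the catalyst antipode is used if the sense proves opposite.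

Step 5
Reactants: 6 methyl (2E,5S,6E)-5-hydroxy-7-iodo-3-methylocta-2,6-dienoate
Product: 7 methyl (2E,5S,6E)-5-[(tert-butyldimethylsilyl)oxy]-7-iodo-3-methylocta-2,6-dienoate
Conditions: TBSCl, imidazole, DMF, rt
Reagents that add atoms: tert-butyldimethylsilyl chloride, CC(C)(C)[Si](C)(C)Cl
Why: Standard silylation should protect the secondary allylic alcohol, which later steers the cycloaddition and is finally oxidised to the C1 ketone.

Step 6
Reactants: 8 dimethyl (4R,5R)-2,2-dimethyl-1,3-dioxolane-4,5-dicarboxylate (dimethyl 2,3-O-isopropylidene-L-tartrate)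
Product: 9 methyl (4R,5R)-5-(2-hydroxypropan-2-yl)-2,2-dimethyl-1,3-dioxolane-4-carboxylate
Conditions: MeMgBr (2.1 equiv), THF, −78 → −30 °C
Reagents that add atoms: methylmagnesium bromide, C[Mg]Br
Why: Double Grignard addition to one of the two homotopic esters (the ketone intermediate reacts faster than either ester and the magnesium alkoxide then retards attack at its neighbour) should give the mono-carbinol with both tartrate centres (future C7 and C8) intact, the diol and recovered 8 being separable.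

Step 7
Reactants: 9 methyl (4R,5R)-5-(2-hydroxypropan-2-yl)-2,2-dimethyl-1,3-dioxolane-4-carboxylate
Product: 10 methyl (4R,5S)-2,2-dimethyl-5-(prop-1-en-2-yl)-1,3-dioxolane-4-carboxylate
Conditions: methyl N-(triethylammoniosulfonyl)carbamate, toluene, 60 °C
Reagents that add atoms: none
Why: Burgess dehydration (syn-elimination of the sulfamate) of the tertiary alcohol should take one of the six accessible methyl hydrogens rather than the single hindered ring hydrogen and so give the isopropenyl group.

Step 8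
Reactants: 10 methyl (4R,5S)-2,2-dimethyl-5-(prop-1-en-2-yl)-1,3-dioxolane-4-carboxylate
Product: 11 (4R,5S)-2,2-dimethyl-5-(prop-1-en-2-yl)-1,3-dioxolane-4-carbaldehyde
Conditions: i-Bu2AlH (1.1 equiv), CH2Cl2, −78 °C; aq Rochelle salt
Reagents that add atoms: none
Why: Partial reduction should stop at the aluminium hemiacetal at −78 °C and give the aldehyde on work-up, the trans-dioxolane being the stable configuration at the α-centre.

Step 9
Reactants: 7 vinyl iodide; 11 aldehyde
Product: 12 methyl (2E,5S,6E,8S)-5-[(tert-butyldimethylsilyl)oxy]-8-[(4S,5S)-2,2-dimethyl-5-(prop-1-en-2-yl)-1,3-dioxolan-4-yl]-8-hydroxy-3,7-dimethylocta-2,6-dienoate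
Conditions: CrCl2 (6 equiv), NiCl2 (1 mol %), DMSO, rt
Reagents that add atoms: none
Why: Nozaki–Hiyama–Kishi coupling, in which zerovalent nickel inserts into the vinyl iodide and transmetalation gives an alkenylchromium species with retained E geometry, should add to the aldehyde anti to the dioxolane C–O bond (Felkin–Anh) and set C9 (8,9-anti), the ester and silyl ether being inert.

Step 10
Reactants: 12 NHK allylic alcohol
Product: 13 (2E,5S,6E,8S)-5-[(tert-butyldimethylsilyl)oxy]-8-[(4S,5S)-2,2-dimethyl-5-(prop-1-en-2-yl)-1,3-dioxolan-4-yl]-8-hydroxy-3,7-dimethylocta-2,6-dienoic acid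
Conditions: LiOH·H2O, THF/MeOH/H2O, 40 °C; then 1 M HCl to pH 4, 0 °C
Reagents that add atoms: lithium hydroxide, [Li+].[OH-]
Why: Saponification of the methyl ester is placed before any other ester is present, so no chemoselectivity is needed, and the silyl ether and acetonide should be stable to base.

Step 11
Reactants: 13 hydroxy acid; 14 (R)-2-methylbutanoic acid
Product: 15 (2E,5S,6E,8S)-5-[(tert-butyldimethylsilyl)oxy]-8-[(4R,5S)-2,2-dimethyl-5-(prop-1-en-2-yl)-1,3-dioxolan-4-yl]-3,7-dimethyl-8-{[(2R)-2-methylbutanoyl]oxy}octa-2,6-dienoic acid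
Conditions: 14 (4 equiv), DCC (2 equiv), CH2Cl2, 0 °C; then 13, 4-(dimethylamino)pyridine (0.2 equiv), pyridine, rt; aq NaHCO3/THF
Reagents that add atoms: none
Why: Steglich-type acylation of the C9 alcohol by the symmetrical anhydride made in the flask should install the 2-methylbutanoate without enolising its α-centre, any mixed anhydride at the free carboxyl group being hydrolysed in the bicarbonate work-up.

Step 12
Reactants: 15 acyloxy acid
Product: 18 (1R,4S,5R,7R)-4-[(tert-butyldimethylsilyl)oxy]-7-methyl-2-methylidene-7-{(S)-[(4R,5S)-2,2-dimethyl-5-(prop-1-en-2-yl)-1,3-dioxolan-4-yl]{[(2R)-2-methylbutanoyl]oxy}methyl}bicyclo[3.1.1]heptan-6-one, via acid chloride 16 (not isolated), via vinylketene 17 (not isolated)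
Conditions: 1-chloro-N,N,2-trimethylprop-1-en-1-amine, CH2Cl2, 0 °C → rt; then slow addition to Et3N, toluene, 110 °C (0.005 M)
Reagents that add atoms: none
Why: Intramolecular vinylketene–alkene [2+2] cycloaddition of the bergamotene type should bond the ketene carbonyl carbon (C5) to the less substituted alkene carbon C11 and the ketene α-carbon C4 to C10 suprafacially, so the E alkene puts the C10 methyl syn to the three-carbon bridge, while the C1 silyloxy group stays away from the C10 methyl (allylic 1,3-strain) and thereby selects the alkene face, setting C4, C10 and C11 together.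

Step 13
Reactants: 18 silyloxy cyclobutanone
Product: 19 (1R,4S,5R,7R)-4-hydroxy-7-methyl-2-methylidene-7-{(S)-[(4R,5S)-2,2-dimethyl-5-(prop-1-en-2-yl)-1,3-dioxolan-4-yl]{[(2R)-2-methylbutanoyl]oxy}methyl}bicyclo[3.1.1]heptan-6-one
Conditions: HF·pyridine, pyridine, THF, 0 °C → rt
Reagents that add atoms: none
Why: Buffered fluoride desilylation should free the C1 alcohol without opening the acetonide or the non-enolisable cyclobutanone.

Step 14
Reactants: 19 hydroxy cyclobutanone
Product: 21 (1R,5R,7R)-4,7-dimethyl-7-{(S)-[(4R,5S)-2,2-dimethyl-5-(prop-1-en-2-yl)-1,3-dioxolan-4-yl]{[(2R)-2-methylbutanoyl]oxy}methyl}bicyclo[3.1.1]hept-3-ene-2,6-dione, via exocyclic β,γ-enone 20 (not isolated)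
Conditions: Dess–Martin periodinane, NaHCO3, CH2Cl2, 0 °C; then Et3N, rt
Reagents that add atoms: none
Why: Dess–Martin oxidation should give the β,γ-unsaturated ketone and Et3N should move the exocyclic double bond into conjugation through the dienolate (thermodynamic verbenone-type enone), which also erases the auxiliary C1 stereocentre, the bridgehead between the two carbonyl groups being unable to enolise.

Step 15
Reactants: 21 enedione
Product: 22 C5 (cyclobutanone) N-tosylhydrazone of 21
Conditions: TsNHNH2 (1.05 equiv), MgSO4, THF, rt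
Reagents that add atoms: 4-methylbenzenesulfonohydrazide, Cc1ccc(cc1)S(=O)(=O)NN
Why: Condensation should take place at the strained, more electrophilic cyclobutanone and not at the hindered conjugated enone carbonyl, aprotic base-free conditions being chosen to avoid retro-Claisen opening of the non-enolisable 1,3-diketone.

Step 16
Reactants: 22 tosylhydrazone
Product: 25 (4R,5S,7S,8R,9S,10R,11R)-7,8-(isopropylidenedioxy)-9-{[(2R)-2-methylbutanoyl]oxy}longipin-2-en-1-one, via cyclised tosylhydrazide 23 (not isolated), via diazene 24 (not isolated)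
Conditions: Fe(acac)3 (0.3 equiv), PhSiH3, EtOH/THF, 60 °C; then NaOAc, EtOH, 80 °C
Reagents that add atoms: none
Why: Hydrogen-atom transfer from the iron hydride to the CH2 terminus of the isopropenyl group creates the second C6 methyl and a nucleophilic tertiary radical at C6, which adds to the hydrazone carbon C5; the hydrazinyl radical is reduced and protonated to hydrazide 23, NaOAc expels p-toluenesulfinate to give diazene 24, and loss of N2 leaves C5–H. The closest known reaction type is the iron-hydride-initiated reductive radical alkylation of alkene-tethered ketone tosylhydrazones (traceless alkene–ketone coupling), applied here to a cyclobutanone hydrazone. The seven-membered ring closes in the 7-exo-trig mode onto C=N. C5 is the only new stereocentre and is fixed by the ring system, because the chain on C10 can reach only the face of the four-membered ring opposite to the C1–C3 bridge, so C6 ends anti and H syn to that bridge, while C7, C8 and C9 are untouched. The step needs hydrogen-atom transfer to the electron-rich 1,1-disubstituted alkene rather than to the hindered β,β-disubstituted enone, and ring closure faster than reduction of the radical; the cis-1,3 placement of chain and C5 on the cyclobutane, the substitution along the tether and the strain released at the cyclobutanone-derived C=N carbon should favour closure.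

Step 17
Reactants: 25 acetonide
Product: 26 (4R,5S,7S,8R,9S,10R,11R)-7,8-dihydroxy-9-{[(2R)-2-methylbutanoyl]oxy}longipin-2-en-1-one
Conditions: AcOH/H2O (4:1), 40 °C
Reagents that add atoms: none
Why: Acid hydrolysis of the strained trans-fused acetonide should free the C7 and C8 hydroxyls under conditions too mild for acyl migration or ester cleavage.

Step 18
Reactants: 26 diol; 27 angelic acid
Product: 28 (4R,5S,7S,8R,9S,10R,11R)-8-(angeloyloxy)-7-hydroxy-9-{[(2R)-2-methylbutanoyl]oxy}longipin-2-en-1-one (target)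
Conditions: 27, 2,4,6-trichlorobenzoyl chloride, Et3N, toluene, rt; then 26, 75 °C
Reagents that add atoms: none
Why: Yamaguchi-type acylation through the angelic 2,4,6-trichlorobenzoic mixed anhydride should keep the Z geometry of the angeloyl group and go to the C8 hydroxyl, the C7 hydroxyl being neopentylic (next to the quaternary C6) and much more hindered.

Compound list
1 | but-2-yn-1-ol | CC#CCO | starting material
2 | (E)-3-iodobut-2-en-1-ol | I/C(C)=C/CO | intermediate
3 | (E)-3-iodobut-2-enal | I/C(C)=C/C=O | intermediate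
4 | methyl 3-methylbut-2-enoate | CC(C)=CC(=O)OC | starting material
5 | tert-butyl[(1-methoxy-3-methylbuta-1,3-dien-1-yl)oxy]dimethylsilane | C=C(C)C=C(OC)O[Si](C)(C)C(C)(C)C | intermediate
6 | methyl (2E,5S,6E)-5-hydroxy-7-iodo-3-methylocta-2,6-dienoate | COC(=O)/C=C(C)/C[C@H](O)/C=C(C)/I | intermediate
7 | methyl (2E,5S,6E)-5-[(tert-butyldimethylsilyl)oxy]-7-iodo-3-methylocta-2,6-dienoate | COC(=O)/C=C(C)/C[C@H](O[Si](C)(C)C(C)(C)C)/C=C(C)/I | intermediate
8 | dimethyl (4R,5R)-2,2-dimethyl-1,3-dioxolane-4,5-dicarboxylate | COC(=O)[C@@H]1OC(C)(C)O[C@H]1C(=O)OC | starting material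
9 | methyl (4R,5R)-5-(2-hydroxypropan-2-yl)-2,2-dimethyl-1,3-dioxolane-4-carboxylate | COC(=O)[C@@H]1OC(C)(C)O[C@H]1C(C)(C)O | intermediate
10 | methyl (4R,5S)-2,2-dimethyl-5-(prop-1-en-2-yl)-1,3-dioxolane-4-carboxylate | COC(=O)[C@@H]1OC(C)(C)O[C@H]1C(C)=C | intermediate
11 | (4R,5S)-2,2-dimethyl-5-(prop-1-en-2-yl)-1,3-dioxolane-4-carbaldehyde | O=C[C@@H]1OC(C)(C)O[C@H]1C(C)=C | intermediate
12 | methyl (2E,5S,6E,8S)-5-[(tert-butyldimethylsilyl)oxy]-8-[(4S,5S)-2,2-dimethyl-5-(prop-1-en-2-yl)-1,3-dioxolan-4-yl]-8-hydroxy-3,7-dimethylocta-2,6-dienoate | COC(=O)/C=C(C)/C[C@H](O[Si](C)(C)C(C)(C)C)/C=C(C)/[C@H](O)[C@@H]1OC(C)(C)O[C@H]1C(C)=C | intermediate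
13 | (2E,5S,6E,8S)-5-[(tert-butyldimethylsilyl)oxy]-8-[(4S,5S)-2,2-dimethyl-5-(prop-1-en-2-yl)-1,3-dioxolan-4-yl]-8-hydroxy-3,7-dimethylocta-2,6-dienoic acid | OC(=O)/C=C(C)/C[C@H](O[Si](C)(C)C(C)(C)C)/C=C(C)/[C@H](O)[C@@H]1OC(C)(C)O[C@H]1C(C)=C | intermediate
14 | (R)-2-methylbutanoic acid | OC(=O)[C@H](C)CC | starting material
15 | (2E,5S,6E,8S)-5-[(tert-butyldimethylsilyl)oxy]-8-[(4R,5S)-2,2-dimethyl-5-(prop-1-en-2-yl)-1,3-dioxolan-4-yl]-3,7-dimethyl-8-{[(2R)-2-methylbutanoyl]oxy}octa-2,6-dienoic acid | OC(=O)/C=C(C)/C[C@H](O[Si](C)(C)C(C)(C)C)/C=C(C)/[C@H](OC(=O)[C@H](C)CC)[C@@H]1OC(C)(C)O[C@H]1C(C)=C | intermediate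
16 | acid chloride of 15 | ClC(=O)/C=C(C)/C[C@H](O[Si](C)(C)C(C)(C)C)/C=C(C)/[C@H](OC(=O)[C@H](C)CC)[C@@H]1OC(C)(C)O[C@H]1C(C)=C | intermediate (not isolated)
17 | vinylketene from 16 by loss of HCl through the γ-methyl group (3-methylideneocta-1,6-dien-1-one chain, other groups as in 15) | O=C=CC(=C)C[C@H](O[Si](C)(C)C(C)(C)C)/C=C(C)/[C@H](OC(=O)[C@H](C)CC)[C@@H]1OC(C)(C)O[C@H]1C(C)=C | intermediate (not isolated)
18 | (1R,4S,5R,7R)-4-[(tert-butyldimethylsilyl)oxy]-7-methyl-2-methylidene-7-{(S)-[(4R,5S)-2,2-dimethyl-5-(prop-1-en-2-yl)-1,3-dioxolan-4-yl]{[(2R)-2-methylbutanoyl]oxy}methyl}bicyclo[3.1.1]heptan-6-one | O=C1[C@H]2[C@@H](O[Si](C)(C)C(C)(C)C)CC(=C)[C@@H]1[C@@]2(C)[C@H](OC(=O)[C@H](C)CC)[C@@H]3OC(C)(C)O[C@H]3C(C)=C | intermediate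
19 | 4-hydroxy analogue of 18 (free C1 alcohol) | O=C1[C@H]2[C@@H](O)CC(=C)[C@@H]1[C@@]2(C)[C@H](OC(=O)[C@H](C)CC)[C@@H]3OC(C)(C)O[C@H]3C(C)=C | intermediate
20 | 4-methylidenebicyclo[3.1.1]heptane-2,6-dione isomer of 21 (exocyclic double bond, same configuration) | O=C1[C@H]2C(=O)CC(=C)[C@@H]1[C@@]2(C)[C@H](OC(=O)[C@H](C)CC)[C@@H]3OC(C)(C)O[C@H]3C(C)=C | intermediate (not isolated)
21 | (1R,5R,7R)-4,7-dimethyl-7-{(S)-[(4R,5S)-2,2-dimethyl-5-(prop-1-en-2-yl)-1,3-dioxolan-4-yl]{[(2R)-2-methylbutanoyl]oxy}methyl}bicyclo[3.1.1]hept-3-ene-2,6-dione | O=C1[C@H]2C(=O)C=C(C)[C@@H]1[C@@]2(C)[C@H](OC(=O)[C@H](C)CC)[C@@H]3OC(C)(C)O[C@H]3C(C)=C | intermediate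
22 | N-tosylhydrazone of 21 at the cyclobutanone carbon (C5) | Cc1ccc(cc1)S(=O)(=O)NN=C1[C@H]2C(=O)C=C(C)[C@@H]1[C@@]2(C)[C@H](OC(=O)[C@H](C)CC)[C@@H]3OC(C)(C)O[C@H]3C(C)=C | intermediate
23 | 25 bearing a 2-tosylhydrazin-1-yl group on C5 in place of H | CC1(C)O[C@@H]2[C@@H](O1)C(C)(C)[C@]3(NNS(=O)(=O)c5ccc(C)cc5)[C@H]4C(=O)C=C(C)[C@@H]3[C@@]4(C)[C@@H]2OC(=O)[C@H](C)CC | intermediate (not isolated)
24 | 25 bearing a diazenyl group (N=NH) on C5 in place of H | CC1(C)O[C@@H]2[C@@H](O1)C(C)(C)[C@]3(N=N)[C@H]4C(=O)C=C(C)[C@@H]3[C@@]4(C)[C@@H]2OC(=O)[C@H](C)CC | intermediate (not isolated)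
25 | (4R,5S,7S,8R,9S,10R,11R)-7,8-(isopropylidenedioxy)-9-{[(2R)-2-methylbutanoyl]oxy}longipin-2-en-1-one | CC1(C)O[C@@H]2[C@@H](O1)C(C)(C)[C@@H]3[C@H]4C(=O)C=C(C)[C@@H]3[C@@]4(C)[C@@H]2OC(=O)[C@H](C)CC | intermediate
26 | (4R,5S,7S,8R,9S,10R,11R)-7,8-dihydroxy-9-{[(2R)-2-methylbutanoyl]oxy}longipin-2-en-1-one | O[C@@H]1[C@@H](O)C(C)(C)[C@@H]2[C@H]3C(=O)C=C(C)[C@@H]2[C@@]3(C)[C@@H]1OC(=O)[C@H](C)CC | intermediate
27 | angelic acid, (Z)-2-methylbut-2-enoic acid | C/C=C(/C)C(=O)O | starting material
28 | (4R,5S,7S,8R,9S,10R,11R)-8-(angeloyloxy)-7-hydroxy-9-{[(2R)-2-methylbutanoyl]oxy}longipin-2-en-1-one | C/C=C(/C)C(=O)O[C@@H]1[C@@H](O)C(C)(C)[C@@H]2[C@H]3C(=O)C=C(C)[C@@H]2[C@@]3(C)[C@@H]1OC(=O)[C@H](C)CC | target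

Total step count: 18. Longest linear sequence: 14 steps (1 → 2 → 3 → 6 → 7 → 12 → 13 → 15 → 18 → 19 → 21 → 22 → 25 → 26 → 28).

Steps most likely to fail

Step 16. The tertiary radical may capture a hydrogen atom (net hydrogenation of the isopropenyl group) faster than the 7-exo closure, or hydrogen-atom transfer may go to the enone. The fallback sets out from 22 and generates the radical where no metal hydride or alcohol competes. Cobalt-catalysed Markovnikov hydrochlorination of the isopropenyl group (Co(BF4)2·6H2O with potassium 2-[(3,5-di-tert-butyl-2-hydroxybenzylidene)amino]-2,2-diphenylacetate, TsCl, PhSiH3, t-BuOOH, EtOH, rt) should give the tertiary chloride F1. (Me3Si)3SiH and AIBN, added over hours to F1 in toluene at 90 °C, should then give hydrazide 23 by chlorine abstraction, 7-exo addition to C=N and hydrogen transfer to nitrogen. Fragmentation with NaOAc as in step 16 brings the route back at 25.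

Step 12. The ketene may oligomerise instead of adding, because the C10=C11 alkene carries two allylic C–O bonds and is a weak nucleophile; facial selectivity may also erode at 110 °C. The fallback sets out from acid 15 and uses the more electrophilic keteniminium ion. Coupling with pyrrolidine (EDC·HCl, 1-hydroxybenzotriazole, CH2Cl2) should give amide F2. Tf2O and 2,4,6-collidine in 1,2-dichloroethane at 80 °C should form the vinylketeniminium ion, which closes by the same [2+2] mode to the cyclobutaniminium triflate F3. Aqueous NaHCO3 hydrolysis returns to the route at cyclobutanone 18.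

Step 18. Acylation may spread over the C7 and C8 hydroxyls (poor site selectivity). The fallback sets out from diol 26 and differentiates the two hydroxyls by protection. Et3SiOTf and 2,6-lutidine should give the bis(triethylsilyl) ether F4. Pyridinium p-toluenesulfonate in MeOH/CH2Cl2 at 0 °C should remove the less hindered C8 silyl group first and give the C7 silyl ether F5. Angeloylation as in step 18 then gives F6, and HF·pyridine in THF removes the last silyl group to reach 28.

Further compounds
F1 | step 16 | tosylhydrazone 22 with the isopropenyl group replaced by 2-chloropropan-2-yl | Cc1ccc(cc1)S(=O)(=O)NN=C1[C@H]2C(=O)C=C(C)[C@@H]1[C@@]2(C)[C@H](OC(=O)[C@H](C)CC)[C@@H]3OC(C)(C)O[C@H]3C(C)(C)Cl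
F2 | step 12 | pyrrolidine amide of acid 15 | O=C(N1CCCC1)/C=C(C)/C[C@H](O[Si](C)(C)C(C)(C)C)/C=C(C)/[C@H](OC(=O)[C@H](C)CC)[C@@H]1OC(C)(C)O[C@H]1C(C)=C
F3 | step 12 | pyrrolidinium (iminium) triflate corresponding to cyclobutanone 18 | [O-]S(=O)(=O)C(F)(F)F.C1(=[N+]4CCCC4)[C@H]2[C@@H](O[Si](C)(C)C(C)(C)C)CC(=C)[C@@H]1[C@@]2(C)[C@H](OC(=O)[C@H](C)CC)[C@@H]3OC(C)(C)O[C@H]3C(C)=C
F4 | step 18 | 7,8-bis(triethylsilyl) ether of diol 26 | CC[Si](CC)(CC)O[C@@H]1[C@@H](O[Si](CC)(CC)CC)C(C)(C)[C@@H]2[C@H]3C(=O)C=C(C)[C@@H]2[C@@]3(C)[C@@H]1OC(=O)[C@H](C)CC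
F5 | step 18 | 7-O-triethylsilyl ether of diol 26 (free C8 hydroxyl) | O[C@@H]1[C@@H](O[Si](CC)(CC)CC)C(C)(C)[C@@H]2[C@H]3C(=O)C=C(C)[C@@H]2[C@@]3(C)[C@@H]1OC(=O)[C@H](C)CC
F6 | step 18 | 7-O-triethylsilyl ether of target 28 | C/C=C(/C)C(=O)O[C@@H]1[C@@H](O[Si](CC)(CC)CC)C(C)(C)[C@@H]2[C@H]3C(=O)C=C(C)[C@@H]2[C@@]3(C)[C@@H]1OC(=O)[C@H](C)CC
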